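**Strategy.** Everything rests on opening ring D at C3–C3a. C3 carries C6′ of ring P, an acyl carbon that traces back to a carboxyl group on C3. A carboxyl carbon at C3, flanked by the aryl-bearing C2 and the enol-ether carbon C3a of ring F, is what oxidative ring contraction of a 2-aryl-dihydropyran-4-one leaves behind. Trivalent iodine in trimethyl orthoformate shifts the pyranone carbon from the ketone carbon to its α-carbon. One operation thus forms C3–C3a, shrinks the six-membered ring to ring D, sets C3 trans to C2 and delivers the ketone carbon as the C3 methyl ester. The precursor is the (R)-2-aryl-7-methyl-2,3-dihydropyrano[4,3-b]pyran-4,5-dione, its catechol masked as the electron-poor bis-pivalate.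

Key step: step 4

**Remarks on the chemistry (assumptions)**
- The C2 aryl ring is carried as its bis-pivalate and not as a dialkoxyarene. A para-alkoxyphenyl group at C2 is itself a good migrating group (2,3-aryl shift) and is open to attack by trivalent iodine, and a final boron-trihalide ether cleavage would endanger the benzylic C2–O bond. Acyloxy groups remove all three problems.
- C6′ of ring P is at the acyl (ketone) oxidation level in the target; it is reached from the C3 carboxyl carbon by one C-acylation.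
- The (R) centre of the dihydropyranone maps onto (2R,3R)-trans in ring D and in the target, so no descriptor needs changing.
- Of the quinine- and quinidine-derived thioureas, the one that gives the (R) centre is used in step 3.

**Step 1**
Reactants: 1 3,4-dihydroxybenzaldehyde
Product: 2 3,4-bis(pivaloyloxy)benzaldehyde
Conditions: PivCl, Et3N, DMAP (cat.), CH2Cl2, 0 °C → rt
Reagents that add atoms: pivaloyl chloride, CC(C)(C)C(Cl)=O
Why: DMAP-catalysed O-acylation of both phenols gives hindered aryl esters that make the ring electron-poor for step 4 and that tolerate the catalytic amine and the amide bases used later.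

**Step 2**
Reactants: 2 3,4-bis(pivaloyloxy)benzaldehyde; 3 dehydroacetic acid
Product: 4 3-[(E)-3-(3,4-bis(pivaloyloxy)phenyl)acryloyl]-4-hydroxy-6-methyl-2H-pyran-2-one
Conditions: piperidine (cat.), CHCl3, reflux, Dean–Stark trap
Reagents that add atoms: none
Why: Amine-catalysed Claisen–Schmidt (aldol) condensation takes place at the acetyl methyl of 3, which as part of the enolised tricarbonyl system is far more reactive than the 6-methyl, and dehydration under thermodynamic control should give the E-enone.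

**Step 3**
Reactants: 4 the E-enone
Product: 5 (2R)-2-[3,4-bis(pivaloyloxy)phenyl]-7-methyl-2,3-dihydro-4H,5H-pyrano[4,3-b]pyran-4,5-dione
Conditions: N-[3,5-bis(trifluoromethyl)phenyl]-N′-(9-deoxy-epi-quinin-9-yl or 9-deoxy-epi-quinidin-9-yl)thiourea (10 mol%, pseudoenantiomer chosen for the 2R configuration of 5), toluene/CH2Cl2, 0 °C; filtration through acid-washed silica
Reagents that add atoms: none
Why: Bifunctional base/hydrogen-bond catalysis of an intramolecular oxa-Michael addition (6-endo-trig, the flavanone-type chalcone cyclisation), in which the quinuclidine takes the acidic 4-OH, the thiourea binds the enone carbonyl and the chiral ion pair should deliver the oxygen to the Re face of the β-carbon to set C2 as (R), while low temperature and removal of the base limit the reverse reaction.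

**Step 4**
Reactants: 5 the (2R)-dihydropyranopyrandione
Product: 8 methyl (2R,3R)-2-[3,4-bis(pivaloyloxy)phenyl]-6-methyl-4-oxo-2,3-dihydro-4H-furo[3,2-c]pyran-3-carboxylate (trans), via methyl enol ether 6 (not isolated), via iodanyl dimethyl ketal 7 (not isolated)
Conditions: PhI(OAc)2, conc. H2SO4, HC(OMe)3, 0 °C → rt
Reagents that add atoms: trimethyl orthoformate, COC(OC)OC
Why: Acid and orthoformate turn the C4 ketone into methyl enol ether 6, which electrophilic PhI(OAc)2 attacks at C3 on the face anti to the C2 aryl group, and methanol capture of the oxocarbenium ion gives the α-iodanyl ketal 7. With C3–I antiperiplanar to C4–C4a, the electron-rich pyranone carbon C4a (C3a of the product, supported in the bridged transition state by O1 and the ring-F oxygen) moves from C4 to C3 as iodobenzene leaves, and the dimethoxycarbenium ion left at C4 collapses to the methyl ester. The closest known reaction is the ring contraction of flavanones to methyl trans-2-aryl-2,3-dihydrobenzofuran-3-carboxylates by trivalent iodine or trivalent thallium in trimethyl orthoformate. Ring D is closed not by a cyclisation but by this semipinacol-type 1,2-carbon shift (3-exo-tet bridging of C4a onto C3, then cleavage of C4–C4a), which removes one atom from the six-membered ring. C3 is controlled by the C2 centre, since anti iodination followed by inversion at C3 places the ester trans to the aryl group, which is also the more stable arrangement. The step needs the C4a shift to win over a 2,3-shift of the C2 aryl group, dehydrogenation and α-methoxylation: ketalisation lets C4 carry the positive charge, the two acyloxy groups lower the migratory aptitude and oxidisability of the aryl ring, no alkene is present yet, and the low temperature keeps acid-mediated ring opening at C2 slow.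

**Step 5**
Reactants: 8 the trans methyl ester
Product: 9 (2R,3R)-2-[3,4-bis(pivaloyloxy)phenyl]-6-methyl-4-oxo-2,3-dihydro-4H-furo[3,2-c]pyran-3-carboxylic acid
Conditions: LiI, EtOAc, reflux, dark; then 1 M HCl
Reagents that add atoms: none
Why: SN2 O-demethylation of the ester by iodide gives the carboxylate without hydroxide or alkoxide, so the aryl pivalates, the lactone and the base-labile C3–H/C2–O array (prone to E1cB ring opening) should stay intact and no stereocentre is touched.

**Step 6**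
Reactants: 9 the carboxylic acid; 2 3,4-bis(pivaloyloxy)benzaldehyde
Product: 11 (2R,3R)-2-[3,4-bis(pivaloyloxy)phenyl]-6-{2-[3,4-bis(pivaloyloxy)phenyl]-2-hydroxyethyl}-4-oxo-2,3-dihydro-4H-furo[3,2-c]pyran-3-carboxylic acid (both carbinol epimers), via dilithium dienolate carboxylate 10 (not isolated)
Conditions: LiN(SiMe3)2 (2.1 equiv), THF, −78 °C; then 2; then 1 M HCl
Reagents that add atoms: none
Why: Vinylogous aldol addition, in which carboxylate formation shields C3–H, the second equivalent of the non-nucleophilic amide deprotonates the 6-methyl group to the extended dienolate 10, and its exocyclic carbon adds to the aldehyde, the new carbinol centre being left uncontrolled because the next step removes it.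

**Step 7**
Reactants: 11 the hydroxy acid
Product: 12 (2R,3R)-2-[3,4-bis(pivaloyloxy)phenyl]-6-[(E)-2-(3,4-bis(pivaloyloxy)phenyl)ethenyl]-4-oxo-2,3-dihydro-4H-furo[3,2-c]pyran-3-carboxylic acid
Conditions: TsOH·H2O (cat.), toluene, 90 °C
Reagents that add atoms: none
Why: Acid-catalysed dehydration of the benzylic alcohol, driven by conjugation with ring F, should give the E-alkene under thermodynamic control, and an acidic medium cannot enolise C3 or open ring D by elimination.

**Step 8**
Reactants: 12 the styryl acid; 13 2,2,6-trimethyl-4H-1,3-dioxin-4-one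
Product: 16 (2R,3R)-2-[3,4-bis(pivaloyloxy)phenyl]-6-[(E)-2-(3,4-bis(pivaloyloxy)phenyl)ethenyl]-3-[2-(2,2-dimethyl-4-oxo-4H-1,3-dioxin-6-yl)acetyl]-2,3-dihydro-4H-furo[3,2-c]pyran-4-one, via acyl imidazolide 14 (not isolated), via lithium dienolate 15 (not isolated)
Conditions: 12, 1,1′-carbonyldiimidazole, THF, rt; added to 13/LiN(SiMe3)2 (2.5 equiv each), THF, −78 °C; then 1 M HCl (pH 3)
Reagents that add atoms: none
Why: Claisen-type C-acylation of the γ-carbon of dioxinone dienolate 15 by acyl imidazolide 14, in which the first-formed β-diketone equivalent is at once deprotonated at its CH2 by the second equivalent of 15, so the new ketone is protected and C3–H is kept from enolising.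

**Step 9**
Reactants: 16 the keto-dioxinone
Product: 18 the tetrapivalate of the target, (2R,3R)-2-[3,4-bis(pivaloyloxy)phenyl]-6-[(E)-2-(3,4-bis(pivaloyloxy)phenyl)ethenyl]-3-(4-hydroxy-2-oxo-2H-pyran-6-yl)-2,3-dihydro-4H-furo[3,2-c]pyran-4-one, via acylketene 17 (not isolated)
Conditions: toluene, 110 °C
Reagents that add atoms: none
Why: Thermal retro-[4+2] loss of acetone from the dioxinone gives acylketene 17, whose enolised δ-ketone oxygen adds to the ketene (6π-type lactonisation) to close ring P as the 4-hydroxy-2-pyranone under neutral conditions, with no stereocentre involved.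

**Step 10**
Reactants: 18 the tetrapivalate
Product: 19 the target, (2R,3R)-2-(3,4-dihydroxyphenyl)-6-[(E)-2-(3,4-dihydroxyphenyl)ethenyl]-3-(4-hydroxy-2-oxo-2H-pyran-6-yl)-2,3-dihydro-4H-furo[3,2-c]pyran-4-one
Conditions: K2CO3, degassed MeOH, argon, 0 °C → rt; then dilute HCl to pH 3
Reagents that add atoms: none
Why: Zemplén-type methanolysis cleaves the four aryl pivalates while ring P sits as its enolate and C3–H is too weakly acidic to be removed, and if the para-phenoxide opens ring D through a quinone methide, reclosure should return the more stable trans isomer fixed by the untouched C3 centre, with oxygen excluded to protect the catechols.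

**Compound list**
1 | 3,4-dihydroxybenzaldehyde | O=Cc1ccc(O)c(O)c1 | starting material
2 | 3,4-bis(pivaloyloxy)benzaldehyde | CC(C)(C)C(=O)Oc1ccc(C=O)cc1OC(=O)C(C)(C)C | intermediate
3 | dehydroacetic acid | CC(=O)c1c(O)cc(C)oc1=O | starting material
4 | 3-[(E)-3-(3,4-bis(pivaloyloxy)phenyl)acryloyl]-4-hydroxy-6-methyl-2H-pyran-2-one | Cc1cc(O)c(C(=O)/C=C/c2ccc(OC(=O)C(C)(C)C)c(OC(=O)C(C)(C)C)c2)c(=O)o1 | intermediate
5 | (2R)-2-[3,4-bis(pivaloyloxy)phenyl]-7-methyl-2,3-dihydro-4H,5H-pyrano[4,3-b]pyran-4,5-dione | O=C1C[C@H](c2ccc(OC(=O)C(C)(C)C)c(OC(=O)C(C)(C)C)c2)Oc2cc(C)oc(=O)c21 | intermediate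
6 | (2R)-2-[3,4-bis(pivaloyloxy)phenyl]-4-methoxy-7-methyl-2H,5H-pyrano[4,3-b]pyran-5-one (methyl enol ether) | COC1=C[C@H](c2ccc(OC(=O)C(C)(C)C)c(OC(=O)C(C)(C)C)c2)Oc2cc(C)oc(=O)c21 | intermediate
7 | (2S,3S)-3-[acetoxy(phenyl)-λ3-iodanyl]-2-[3,4-bis(pivaloyloxy)phenyl]-4,4-dimethoxy-7-methyl-3,4-dihydro-2H,5H-pyrano[4,3-b]pyran-5-one | COC1(OC)[C@@H]([I](OC(C)=O)c2ccccc2)[C@H](c2ccc(OC(=O)C(C)(C)C)c(OC(=O)C(C)(C)C)c2)Oc2cc(C)oc(=O)c21 | intermediate
8 | methyl (2R,3R)-2-[3,4-bis(pivaloyloxy)phenyl]-6-methyl-4-oxo-2,3-dihydro-4H-furo[3,2-c]pyran-3-carboxylate | COC(=O)[C@@H]1c2c(cc(C)oc2=O)O[C@H]1c1ccc(OC(=O)C(C)(C)C)c(OC(=O)C(C)(C)C)c1 | intermediate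
9 | (2R,3R)-2-[3,4-bis(pivaloyloxy)phenyl]-6-methyl-4-oxo-2,3-dihydro-4H-furo[3,2-c]pyran-3-carboxylic acid | OC(=O)[C@@H]1c2c(cc(C)oc2=O)O[C@H]1c1ccc(OC(=O)C(C)(C)C)c(OC(=O)C(C)(C)C)c1 | intermediate
10 | dilithium salt of 9 deprotonated at CO2H and at the 6-methyl group (6-methylene-4-oxido dienolate) | [Li+].[Li+].[O-]C(=O)[C@@H]1C2=C([O-])OC(=C)C=C2O[C@H]1c1ccc(OC(=O)C(C)(C)C)c(OC(=O)C(C)(C)C)c1 | intermediate
11 | (2R,3R)-2-[3,4-bis(pivaloyloxy)phenyl]-6-{2-[3,4-bis(pivaloyloxy)phenyl]-2-hydroxyethyl}-4-oxo-2,3-dihydro-4H-furo[3,2-c]pyran-3-carboxylic acid (carbinol epimers) | OC(=O)[C@@H]1c2c(cc(CC(O)c3ccc(OC(=O)C(C)(C)C)c(OC(=O)C(C)(C)C)c3)oc2=O)O[C@H]1c1ccc(OC(=O)C(C)(C)C)c(OC(=O)C(C)(C)C)c1 | intermediate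
12 | (2R,3R)-2-[3,4-bis(pivaloyloxy)phenyl]-6-[(E)-2-(3,4-bis(pivaloyloxy)phenyl)ethenyl]-4-oxo-2,3-dihydro-4H-furo[3,2-c]pyran-3-carboxylic acid | OC(=O)[C@@H]1c2c(cc(/C=C/c3ccc(OC(=O)C(C)(C)C)c(OC(=O)C(C)(C)C)c3)oc2=O)O[C@H]1c1ccc(OC(=O)C(C)(C)C)c(OC(=O)C(C)(C)C)c1 | intermediate
13 | 2,2,6-trimethyl-4H-1,3-dioxin-4-one | CC1=CC(=O)OC(C)(C)O1 | starting material
14 | acyl imidazolide of 12 | O=C(n1ccnc1)[C@@H]1c2c(cc(/C=C/c3ccc(OC(=O)C(C)(C)C)c(OC(=O)C(C)(C)C)c3)oc2=O)O[C@H]1c1ccc(OC(=O)C(C)(C)C)c(OC(=O)C(C)(C)C)c1 | intermediate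
15 | lithium dienolate of 13 | [Li+].C=C1C=C([O-])OC(C)(C)O1 | intermediate
16 | (2R,3R)-2-[3,4-bis(pivaloyloxy)phenyl]-6-[(E)-2-(3,4-bis(pivaloyloxy)phenyl)ethenyl]-3-[2-(2,2-dimethyl-4-oxo-4H-1,3-dioxin-6-yl)acetyl]-2,3-dihydro-4H-furo[3,2-c]pyran-4-one | CC1(C)OC(=O)C=C(CC(=O)[C@@H]2c3c(cc(/C=C/c4ccc(OC(=O)C(C)(C)C)c(OC(=O)C(C)(C)C)c4)oc3=O)O[C@H]2c2ccc(OC(=O)C(C)(C)C)c(OC(=O)C(C)(C)C)c2)O1 | intermediate
17 | acylketene from 16 (3,5-dioxo-5-[ring D C3]-pent-1-en-1-one) | O=C=CC(=O)CC(=O)[C@@H]1c2c(cc(/C=C/c3ccc(OC(=O)C(C)(C)C)c(OC(=O)C(C)(C)C)c3)oc2=O)O[C@H]1c1ccc(OC(=O)C(C)(C)C)c(OC(=O)C(C)(C)C)c1 | intermediate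
18 | (2R,3R)-2-[3,4-bis(pivaloyloxy)phenyl]-6-[(E)-2-(3,4-bis(pivaloyloxy)phenyl)ethenyl]-3-(4-hydroxy-2-oxo-2H-pyran-6-yl)-2,3-dihydro-4H-furo[3,2-c]pyran-4-one | O=c1cc(O)cc([C@@H]2c3c(cc(/C=C/c4ccc(OC(=O)C(C)(C)C)c(OC(=O)C(C)(C)C)c4)oc3=O)O[C@H]2c2ccc(OC(=O)C(C)(C)C)c(OC(=O)C(C)(C)C)c2)o1 | intermediate
19 | (2R,3R)-2-(3,4-dihydroxyphenyl)-6-[(E)-2-(3,4-dihydroxyphenyl)ethenyl]-3-(4-hydroxy-2-oxo-2H-pyran-6-yl)-2,3-dihydro-4H-furo[3,2-c]pyran-4-one | O=c1cc(O)cc([C@@H]2c3c(cc(/C=C/c4ccc(O)c(O)c4)oc3=O)O[C@H]2c2ccc(O)c(O)c2)o1 | target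

**Step count.** Total: 10 steps. Longest linear sequence: 10 steps (1 → 19); aldehyde 2 is used twice.

**Steps most likely to fail**

Step 4. The shift of the pyranone carbon may lose out to dehydrogenation or methanol substitution of the α-iodanyl group, or the acid may open the dihydropyranone at C2 and erode its configuration. The fallback keeps the same bond formation but reaches it by a Wolff ring contraction; it sets out from 5 and comes back at 8. Condensation of 5 at C3 with dimethylformamide dimethyl acetal (toluene, 80 °C) should give the enaminone F1. Diazo transfer with p-toluenesulfonyl azide (CH2Cl2, rt) should give the α-diazoketone F2, which has no C3–H and so cannot open by elimination. Irradiation at 365 nm (or heating) in methanol expels dinitrogen, and the pyranone carbon migrates to the carbene carbon to give the ring-contracted ketene F3. Methanol traps F3 as the ester, and catalytic Et3N equilibrates C3 to the trans isomer 8.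

Step 3. The very acidic 4-OH may form a tight, weakly electrophilic ion pair that cyclises slowly and with poor facial selectivity, and reversible ring opening may erode C2. The fallback replaces asymmetric catalysis by resolution; it sets out from 4 and comes back at 5. Cyclisation of 4 with an achiral amine (DABCO, toluene, rt) gives the racemic dihydropyranone F4. Preparative chromatography on a chiral stationary phase (supercritical CO2/MeOH) separates 5 from the (S)-enantiomer F5. F5 is racemised by the same amine-mediated ring opening and closure and recycled.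

Step 8. The basic dienolate may deprotonate C3–H of the acyl imidazolide (ketene formation, then β-elimination of the ring-F oxygen with loss of ring D and both stereocentres), or may attack a pivalate. The fallback is base-free in the acylation; it sets out from 12 and comes back at 18, bypassing 16. Oxalyl chloride with catalytic DMF (CH2Cl2, 0 °C) should give the acid chloride F6. Mukaiyama-type γ-acylation of 1-methoxy-1,3-bis(trimethylsilyloxy)buta-1,3-diene (CH2Cl2, −78 → 20 °C, aqueous work-up) should give the methyl 3,5-dioxopentanoate F7. Lactonisation of F7 with DBU (THF, rt) closes ring P to give 18.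

**Further compounds**
F1 | step 4 | (2S)-2-[3,4-bis(pivaloyloxy)phenyl]-3-[(E)-(dimethylamino)methylidene]-7-methyl-2,3-dihydro-4H,5H-pyrano[4,3-b]pyran-4,5-dione (same spatial arrangement at C2 as 5) | CN(C)/C=C1/C(=O)c2c(cc(C)oc2=O)O[C@H]1c1ccc(OC(=O)C(C)(C)C)c(OC(=O)C(C)(C)C)c1
F2 | step 4 | (2S)-2-[3,4-bis(pivaloyloxy)phenyl]-3-diazo-7-methyl-2,3-dihydro-4H,5H-pyrano[4,3-b]pyran-4,5-dione | [N-]=[N+]=C1C(=O)c2c(cc(C)oc2=O)O[C@H]1c1ccc(OC(=O)C(C)(C)C)c(OC(=O)C(C)(C)C)c1
F3 | step 4 | (2S)-2-[3,4-bis(pivaloyloxy)phenyl]-6-methyl-3-(oxomethylidene)-2,3-dihydro-4H-furo[3,2-c]pyran-4-one (ketene) | O=C=C1c2c(cc(C)oc2=O)O[C@H]1c1ccc(OC(=O)C(C)(C)C)c(OC(=O)C(C)(C)C)c1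
F4 | step 3 | racemic 2-[3,4-bis(pivaloyloxy)phenyl]-7-methyl-2,3-dihydro-4H,5H-pyrano[4,3-b]pyran-4,5-dione | O=C1CC(c2ccc(OC(=O)C(C)(C)C)c(OC(=O)C(C)(C)C)c2)Oc2cc(C)oc(=O)c21
F5 | step 3 | (2S)-2-[3,4-bis(pivaloyloxy)phenyl]-7-methyl-2,3-dihydro-4H,5H-pyrano[4,3-b]pyran-4,5-dione | O=C1C[C@@H](c2ccc(OC(=O)C(C)(C)C)c(OC(=O)C(C)(C)C)c2)Oc2cc(C)oc(=O)c21
F6 | step 8 | (2R,3R)-2-[3,4-bis(pivaloyloxy)phenyl]-6-[(E)-2-(3,4-bis(pivaloyloxy)phenyl)ethenyl]-4-oxo-2,3-dihydro-4H-furo[3,2-c]pyran-3-carbonyl chloride | O=C(Cl)[C@@H]1c2c(cc(/C=C/c3ccc(OC(=O)C(C)(C)C)c(OC(=O)C(C)(C)C)c3)oc2=O)O[C@H]1c1ccc(OC(=O)C(C)(C)C)c(OC(=O)C(C)(C)C)c1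
F7 | step 8 | methyl 5-{(2R,3R)-2-[3,4-bis(pivaloyloxy)phenyl]-6-[(E)-2-(3,4-bis(pivaloyloxy)phenyl)ethenyl]-4-oxo-2,3-dihydro-4H-furo[3,2-c]pyran-3-yl}-3,5-dioxopentanoate | COC(=O)CC(=O)CC(=O)[C@@H]1c2c(cc(/C=C/c3ccc(OC(=O)C(C)(C)C)c(OC(=O)C(C)(C)C)c3)oc2=O)O[C@H]1c1ccc(OC(=O)C(C)(C)C)c(OC(=O)C(C)(C)C)c1
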